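**Retrosynthetic overview**
1. Target 21 ⇐ 20 by Shi epoxidation of the side-chain trisubstituted alkene (oxirane formed last); 20 ⇐ aryl ether 19 ⇐ triol 16 by double angeloylation.
2. 16 ⇐ alkenyl bromide 13 + 4-methylpent-3-enal 15 by asymmetric Nozaki–Hiyama–Kishi coupling (side-chain C–C bond and carbinol centre).
3. 13 ⇐ enone 7 by trans α′-hydroxylation, Mitsunobu inversion (cis C–O), Luche reduction, hydroxyl-directed epoxidation and chloride opening.
4. Key step: 7 ⇐ 5 ⇐ cyclobutanone 3 + propyne 4 by an enantioselective nickel-catalysed two-carbon ring expansion (4 → 6) that builds the only carbocycle and its first stereocentre.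
5. 3 ⇐ 3-bromocyclobutanone 1 + (1-bromoethenyl)trimethylsilane 2 by reductive cross-coupling; ring order: cyclohexene (step 2), then oxirane (step 13).

Assumption: the carbene enantiomer in step 2 is chosen so that 5 is formed as drawn. In the other ligand-controlled steps (10 and the fallbacks) the ligand enantiomer called for or named is taken to give the drawn configuration; if the sense proves opposite, the mirror-image ligand is used.

**Step 1**
Reactants: 1 3-bromocyclobutan-1-one; 2 (1-bromoethenyl)trimethylsilane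
Product: 3 3-[1-(trimethylsilyl)ethenyl]cyclobutan-1-one
Conditions: NiBr2(dme) (10 mol%), 4,4′-di-tert-butyl-2,2′-bipyridine (10 mol%), Zn dust (2 equiv), NaI (0.5 equiv), DMA, 25 °C
Reagents that add atoms: none
Why: Nickel-catalysed reductive cross-electrophile coupling joins the secondary alkyl bromide (via its radical) to the alkenyl bromide without an organometallic reagent that would attack the strained ketone; 3 is achiral (mirror plane through C1 and C3).

**Step 2**
Reactants: 3 3-[1-(trimethylsilyl)ethenyl]cyclobutan-1-one; 4 propyne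
Product: 5 (5S)-2-methyl-5-[1-(trimethylsilyl)ethenyl]cyclohex-2-en-1-one
Conditions: Ni(cod)2 (10 mol%), trans-1,3-bis(2,6-diisopropylphenyl)-4,5-diphenylimidazolidin-2-ylidene (12 mol%, enantiomer as required for the S enone), propyne (3 equiv, slow addition), toluene, 60 °C
Reagents that add atoms: none
Why: Proposed new method: enantioselective, regiocontrolled two-carbon ring expansion of a prochiral 3-substituted cyclobutanone by formal insertion of propyne into a C(=O)–CH2 bond; zerovalent nickel couples C=O and alkyne oxidatively to an oxanickelacyclopentene, the very bulky carbene placing the methyl-bearing alkyne carbon on the carbonyl carbon, strain-driven β-carbon elimination then cleaves one of the two enantiotopic ring bonds (the C2-symmetric chiral carbene chooses which, fixing C5 as S), and C(sp2)–C(sp3) reductive elimination closes the cyclohexenone; the closest known reactions are the achiral Ni(cod)2/PCy3 insertion of internal alkynes into cyclobutanones and the ligand-size-controlled regiochemistry of nickel–carbene aldehyde–alkyne couplings.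

**Step 3**
Reactants: 5 (5S)-2-methyl-5-[1-(trimethylsilyl)ethenyl]cyclohex-2-en-1-one
Product: 7 (5S)-5-(1-bromoethenyl)-2-methylcyclohex-2-en-1-one, via vicinal dibromide 6 (not isolated)
Conditions: Br2 (1.05 equiv), CH2Cl2, −78 °C; then Bu4NF, THF, 0 °C
Reagents that add atoms: bromine (BrBr)
Why: Bromodesilylation by addition–elimination: Br2 adds to the electron-rich vinylsilane (the enone C=C is deactivated) and fluoride triggers anti β-elimination of Me3Si and Br, leaving bromine on the carbon that carried silicon; C5 is untouched.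

**Step 4**
Reactants: 7 (5S)-5-(1-bromoethenyl)-2-methylcyclohex-2-en-1-one
Product: 9 (5S,6R)-5-(1-bromoethenyl)-6-hydroxy-2-methylcyclohex-2-en-1-one, via lithium dienolate 8 (not isolated)
Conditions: LiN(i-Pr)2, THF, −78 °C; 2-(benzenesulfonyl)-3-phenyloxaziridine, −78 °C; AcOH quench
Reagents that add atoms: 2-(benzenesulfonyl)-3-phenyloxaziridine (O=S(=O)(c1ccccc1)N1OC1c1ccccc1)
Why: Kinetic α′-deprotonation and Davis hydroxylation of the cross-conjugated enolate; the oxidant attacks C6 anti to the C5 substituent, giving the trans ketol, which is also the thermodynamically preferred diequatorial epimer.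

**Step 5**
Reactants: 9 (5S,6R)-5-(1-bromoethenyl)-6-hydroxy-2-methylcyclohex-2-en-1-one
Product: 10 (5S,6S)-5-(1-bromoethenyl)-6-(4-methoxyphenoxy)-2-methylcyclohex-2-en-1-one
Conditions: 4-methoxyphenol, PPh3, DIAD, toluene, 0→23 °C
Reagents that add atoms: 4-methoxyphenol (COc1ccc(O)cc1)
Why: Mitsunobu etherification displaces the activated hydroxyl by SN2 with inversion at C6, turning the trans ketol into the cis 6-aryloxy ketone and installing a non-migrating, oxidatively removable protecting group.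

**Step 6**
Reactants: 10 (5S,6S)-5-(1-bromoethenyl)-6-(4-methoxyphenoxy)-2-methylcyclohex-2-en-1-one
Product: 11 (1R,5S,6S)-5-(1-bromoethenyl)-6-(4-methoxyphenoxy)-2-methylcyclohex-2-en-1-ol
Conditions: NaBH4, CeCl3·7H2O, MeOH, −78 °C
Reagents that add atoms: none
Why: Luche 1,2-reduction; hydride adds from the face opposite the axial C6 aryloxy group, giving the pseudo-equatorial allylic alcohol cis to both the C6 oxygen and the C5 substituent (as carvone gives cis-carveol).

**Step 7**
Reactants: 11 (1R,5S,6S)-5-(1-bromoethenyl)-6-(4-methoxyphenoxy)-2-methylcyclohex-2-en-1-ol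
Product: 12 (1S,2S,3S,4S,6R)-4-(1-bromoethenyl)-3-(4-methoxyphenoxy)-1-methyl-7-oxabicyclo[4.1.0]heptan-2-ol
Conditions: VO(acac)2 (5 mol%), t-BuOOH (1.5 equiv), CH2Cl2, 0→23 °C
Reagents that add atoms: tert-butyl hydroperoxide (CC(C)(C)OO)
Why: Hydroxyl-directed vanadium-catalysed epoxidation delivers oxygen to the face of the trisubstituted ring alkene that carries the allylic OH, setting both epoxide carbons syn to it; the bromoalkene is not a substrate.

**Step 8**
Reactants: 12 (1S,2S,3S,4S,6R)-4-(1-bromoethenyl)-3-(4-methoxyphenoxy)-1-methyl-7-oxabicyclo[4.1.0]heptan-2-ol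
Product: 13 (1S,2S,3S,4S,6S)-4-(1-bromoethenyl)-6-chloro-3-(4-methoxyphenoxy)-1-methylcyclohexane-1,2-diol
Conditions: TiCl(Oi-Pr)3 (1.5 equiv), CH2Cl2, −20→0 °C; aqueous tartaric acid work-up
Reagents that add atoms: chlorotitanium triisopropoxide TiCl(Oi-Pr)3 (CC(C)O[Ti](Cl)(OC(C)C)OC(C)C)
Why: Titanium-assisted opening of a 2,3-epoxy alcohol at C3; chloride attacks the secondary epoxide carbon anti (trans-diaxial, Fürst–Plattner; the tertiary carbon is deactivated by the adjacent oxygenated carbon), giving chloride trans to the new tertiary OH.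

**Step 9**
Reactants: 14 4-methylpent-3-en-1-ol
Product: 15 4-methylpent-3-enal
Conditions: Dess–Martin periodinane, pyridine, CH2Cl2, 0 °C; used at once as a solution
Reagents that add atoms: none
Why: Dess–Martin oxidation under buffered, non-basic conditions gives the β,γ-unsaturated aldehyde without moving the double bond into conjugation.

**Step 10**
Reactants: 13 (1S,2S,3S,4S,6S)-4-(1-bromoethenyl)-6-chloro-3-(4-methoxyphenoxy)-1-methylcyclohexane-1,2-diol; 15 4-methylpent-3-enal
Product: 16 (1S,2S,3S,4R,6S)-6-chloro-4-[(3S)-3-hydroxy-6-methylhepta-1,5-dien-2-yl]-3-(4-methoxyphenoxy)-1-methylcyclohexane-1,2-diol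
Conditions: CrCl2 (4 equiv), Kishi-type chiral oxazoline–sulfonamide ligand (4.4 equiv, enantiomer giving the S carbinol), Et3N, NiCl2·(2,9-dimethyl-1,10-phenanthroline) (10 mol%), THF/MeCN, 23 °C; aqueous work-up
Reagents that add atoms: none
Why: Nozaki–Hiyama–Kishi coupling (nickel activates the alkenyl bromide, chromium carries the alkenyl group to the aldehyde) tolerates the free hydroxyls and the alkyl chloride, and the chiral ligand on chromium selects the aldehyde face to set the S carbinol.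

**Step 11**
Reactants: 16 (1S,2S,3S,4R,6S)-6-chloro-4-[(3S)-3-hydroxy-6-methylhepta-1,5-dien-2-yl]-3-(4-methoxyphenoxy)-1-methylcyclohexane-1,2-diol; 17 angelic acid
Product: 19 (1S,2S,3S,5R,6S)-3-chloro-2-hydroxy-6-(4-methoxyphenoxy)-2-methyl-5-[(3S)-6-methyl-3-{[(2Z)-2-methylbut-2-enoyl]oxy}hepta-1,5-dien-2-yl]cyclohexyl (2Z)-2-methylbut-2-enoate, via mixed anhydride 18 (not isolated)
Conditions: 17 (3 equiv), 2,4,6-trichlorobenzoyl chloride, Et3N, toluene, 23 °C, filter; then 16, toluene, 80 °C (no DMAP)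
Reagents that add atoms: none
Why: Yamaguchi-type mixed-anhydride esterification without DMAP transfers the angeloyl group without Z→E isomerisation; both secondary hydroxyls are acylated, the tertiary one is inert, and no stereocentre changes.

**Step 12**
Reactants: 19 (1S,2S,3S,5R,6S)-3-chloro-2-hydroxy-6-(4-methoxyphenoxy)-2-methyl-5-[(3S)-6-methyl-3-{[(2Z)-2-methylbut-2-enoyl]oxy}hepta-1,5-dien-2-yl]cyclohexyl (2Z)-2-methylbut-2-enoate
Product: 20 (1S,2S,3S,5R,6S)-3-chloro-2,6-dihydroxy-2-methyl-5-[(3S)-6-methyl-3-{[(2Z)-2-methylbut-2-enoyl]oxy}hepta-1,5-dien-2-yl]cyclohexyl (2Z)-2-methylbut-2-enoate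
Conditions: (NH4)2Ce(NO3)6 (2.5 equiv), MeCN/H2O 4:1, 0 °C
Reagents that add atoms: none
Why: Oxidative dearylation of the 4-methoxyphenyl ether (to benzoquinone) frees the C6 hydroxyl while esters, chlorohydrin and alkenes survive; being an ether, the group could not migrate onto the neighbouring hydroxyl in earlier steps.

**Step 13**
Reactants: 20 (1S,2S,3S,5R,6S)-3-chloro-2,6-dihydroxy-2-methyl-5-[(3S)-6-methyl-3-{[(2Z)-2-methylbut-2-enoyl]oxy}hepta-1,5-dien-2-yl]cyclohexyl (2Z)-2-methylbut-2-enoate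
Product: 21 (1S,2S,3S,5R,6S)-3-chloro-5-{(3S)-4-[(2R)-3,3-dimethyloxiran-2-yl]-3-{[(2Z)-2-methylbut-2-enoyl]oxy}but-1-en-2-yl}-2,6-dihydroxy-2-methylcyclohexyl (2Z)-2-methylbut-2-enoate
Conditions: Shi ketone (D-fructose-derived, 1.5 equiv in portions), 2KHSO5·KHSO4·K2SO4, NaHCO3, MeCN/aq. Na2EDTA, 0 °C, pH 7–8
Reagents that add atoms: potassium peroxymonosulfate KHSO5 ([K+].[O-]S(=O)(=O)OO)
Why: Shi asymmetric epoxidation: the fructose-derived dioxirane attacks only the electron-rich trisubstituted alkene (the 1,1-disubstituted alkene next to an ester and the angelate alkenes are too electron-poor) through the spiro transition state to give the R epoxide under reagent control, and the near-neutral pH keeps the trans chlorohydrin from closing.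

**Compound list**
1 | 3-bromocyclobutan-1-one | O=C1CC(Br)C1 | starting material
2 | (1-bromoethenyl)trimethylsilane | C=C(Br)[Si](C)(C)C | starting material
3 | 3-[1-(trimethylsilyl)ethenyl]cyclobutan-1-one | C=C([Si](C)(C)C)C1CC(=O)C1 | intermediate
4 | propyne | CC#C | starting material
5 | (5S)-2-methyl-5-[1-(trimethylsilyl)ethenyl]cyclohex-2-en-1-one | C=C([Si](C)(C)C)[C@H]1CC=C(C)C(=O)C1 | intermediate
6 | (5S)-5-[1,2-dibromo-1-(trimethylsilyl)ethyl]-2-methylcyclohex-2-en-1-one (both epimers at the silyl-bearing carbon) | BrCC(Br)([Si](C)(C)C)[C@H]1CC=C(C)C(=O)C1 | intermediate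
7 | (5S)-5-(1-bromoethenyl)-2-methylcyclohex-2-en-1-one | C=C(Br)[C@H]1CC=C(C)C(=O)C1 | intermediate
8 | lithium (6S)-6-(1-bromoethenyl)-3-methylcyclohexa-1,3-dien-2-olate | C=C(Br)[C@H]1CC=C(C)C([O-])=C1.[Li+] | intermediate
9 | (5S,6R)-5-(1-bromoethenyl)-6-hydroxy-2-methylcyclohex-2-en-1-one (OH trans to the side chain) | C=C(Br)[C@H]1CC=C(C)C(=O)[C@@H]1O | intermediate
10 | (5S,6S)-5-(1-bromoethenyl)-6-(4-methoxyphenoxy)-2-methylcyclohex-2-en-1-one (aryloxy cis to the side chain) | C=C(Br)[C@H]1CC=C(C)C(=O)[C@H]1Oc1ccc(OC)cc1 | intermediate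
11 | (1R,5S,6S)-5-(1-bromoethenyl)-6-(4-methoxyphenoxy)-2-methylcyclohex-2-en-1-ol (all three substituents cis) | C=C(Br)[C@H]1CC=C(C)[C@@H](O)[C@H]1Oc1ccc(OC)cc1 | intermediate
12 | (1S,2S,3S,4S,6R)-4-(1-bromoethenyl)-3-(4-methoxyphenoxy)-1-methyl-7-oxabicyclo[4.1.0]heptan-2-ol (epoxide cis to OH) | C=C(Br)[C@H]1C[C@H]2O[C@@]2(C)[C@@H](O)[C@H]1Oc1ccc(OC)cc1 | intermediate
13 | (1S,2S,3S,4S,6S)-4-(1-bromoethenyl)-6-chloro-3-(4-methoxyphenoxy)-1-methylcyclohexane-1,2-diol | C=C(Br)[C@H]1C[C@H](Cl)[C@@](C)(O)[C@@H](O)[C@H]1Oc1ccc(OC)cc1 | intermediate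
14 | 4-methylpent-3-en-1-ol | CC(C)=CCCO | starting material
15 | 4-methylpent-3-enal | CC(C)=CCC=O | intermediate
16 | (1S,2S,3S,4R,6S)-6-chloro-4-[(3S)-3-hydroxy-6-methylhepta-1,5-dien-2-yl]-3-(4-methoxyphenoxy)-1-methylcyclohexane-1,2-diol | C=C([C@H](CC=C(C)C)O)[C@H]1C[C@H](Cl)[C@@](C)(O)[C@@H](O)[C@H]1Oc1ccc(OC)cc1 | intermediate
17 | angelic acid, (2Z)-2-methylbut-2-enoic acid | C/C=C(/C)C(=O)O | starting material
18 | (2Z)-2-methylbut-2-enoic 2,4,6-trichlorobenzoic anhydride | C/C=C(/C)C(=O)OC(=O)c1c(Cl)cc(Cl)cc1Cl | intermediate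
19 | (1S,2S,3S,5R,6S)-3-chloro-2-hydroxy-6-(4-methoxyphenoxy)-2-methyl-5-[(3S)-6-methyl-3-{[(2Z)-2-methylbut-2-enoyl]oxy}hepta-1,5-dien-2-yl]cyclohexyl (2Z)-2-methylbut-2-enoate | C=C([C@H](CC=C(C)C)OC(=O)/C(C)=C\C)[C@H]1C[C@H](Cl)[C@@](C)(O)[C@@H](OC(=O)/C(C)=C\C)[C@H]1Oc1ccc(OC)cc1 | intermediate
20 | (1S,2S,3S,5R,6S)-3-chloro-2,6-dihydroxy-2-methyl-5-[(3S)-6-methyl-3-{[(2Z)-2-methylbut-2-enoyl]oxy}hepta-1,5-dien-2-yl]cyclohexyl (2Z)-2-methylbut-2-enoate | C=C([C@H](CC=C(C)C)OC(=O)/C(C)=C\C)[C@H]1C[C@H](Cl)[C@@](C)(O)[C@@H](OC(=O)/C(C)=C\C)[C@H]1O | intermediate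
21 | (1S,2S,3S,5R,6S)-3-chloro-5-{(3S)-4-[(2R)-3,3-dimethyloxiran-2-yl]-3-{[(2Z)-2-methylbut-2-enoyl]oxy}but-1-en-2-yl}-2,6-dihydroxy-2-methylcyclohexyl (2Z)-2-methylbut-2-enoate | C=C([C@H](C[C@H]1OC1(C)C)OC(=O)/C(C)=C\C)[C@H]1C[C@H](Cl)[C@@](C)(O)[C@@H](OC(=O)/C(C)=C\C)[C@H]1O | target

**Step count and risks**
Total steps: 13. Longest linear sequence: 12 (steps 1–8 and 10–13; step 9 is the side branch).

Step 2 (the new ring expansion; risks are propyne oligomerisation, wrong alkyne regiochemistry and low enantioselectivity). The fallback uses known chemistry and sets out from 2. Magnesium in THF gives the Grignard reagent [1-(trimethylsilyl)ethenyl]magnesium bromide F1, which with B(OMe)3 and aqueous acid gives [1-(trimethylsilyl)ethenyl]boronic acid F2. Rhodium-catalysed asymmetric 1,4-addition (Rh(acac)(C2H4)2, (S)-BINAP, dioxane/H2O, 100 °C) of F2 to commercial racemic 6-methylcyclohex-2-en-1-one gives (3S)-6-methyl-3-[1-(trimethylsilyl)ethenyl]cyclohexan-1-one F3 as a mixture at the methyl-bearing carbon, which does not matter. Me3SiI/(Me3Si)2NH gives the more substituted silyl enol ether trimethyl({(5S)-2-methyl-5-[1-(trimethylsilyl)ethenyl]cyclohex-1-en-1-yl}oxy)silane F4, and Saegusa–Ito dehydrogenation with Pd(OAc)2 in MeCN returns to the route at 5.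

Step 5 (Mitsunobu inversion at a hindered α-ketol, with the nucleophile entering cis to the neighbouring substituent; risks are elimination and epimerisation). The fallback sets out from 9. Tf2O and 2,6-lutidine in CH2Cl2 at −78 °C give the isolated α-keto triflate (1R,6S)-6-(1-bromoethenyl)-3-methyl-2-oxocyclohex-3-en-1-yl trifluoromethanesulfonate F5. Preformed potassium 4-methoxyphenoxide with 18-crown-6 in THF at −40 °C then displaces it by SN2 with inversion, returning to the route at 10. This is a two-stage activation and displacement in place of the redox condensation.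

Step 10 (ligand-controlled coupling of a hindered alkenyl bromide on a substrate with free hydroxyls; risks are low conversion and low selectivity at the carbinol). The fallback sets out from 13. Coupling with 15 under achiral, more forcing conditions (CrCl2, NiCl2 cat., DMF) gives the carbinol mixture (1S,2S,3S,4R,6S)-6-chloro-4-[(3RS)-3-hydroxy-6-methylhepta-1,5-dien-2-yl]-3-(4-methoxyphenoxy)-1-methylcyclohexane-1,2-diol F6. MnO2 in CH2Cl2 oxidises only the allylic alcohol to the enone (1S,2S,3S,4R,6S)-6-chloro-3-(4-methoxyphenoxy)-1-methyl-4-(6-methyl-3-oxohepta-1,5-dien-2-yl)cyclohexane-1,2-diol F7. Corey–Bakshi–Shibata reduction ((R)-2-methyl-CBS-oxazaborolidine, catecholborane, toluene, −78 °C) then sets the S carbinol by reagent control, returning to the route at 16.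

**Further compounds**
F1 | step 2 | [1-(trimethylsilyl)ethenyl]magnesium bromide | C=C([Mg]Br)[Si](C)(C)C
F2 | step 2 | [1-(trimethylsilyl)ethenyl]boronic acid | C=C(B(O)O)[Si](C)(C)C
F3 | step 2 | (3S)-6-methyl-3-[1-(trimethylsilyl)ethenyl]cyclohexan-1-one | C=C([Si](C)(C)C)[C@H]1CCC(C)C(=O)C1
F4 | step 2 | trimethyl({(5S)-2-methyl-5-[1-(trimethylsilyl)ethenyl]cyclohex-1-en-1-yl}oxy)silane | C=C([Si](C)(C)C)[C@H]1CCC(C)=C(O[Si](C)(C)C)C1
F5 | step 5 | (1R,6S)-6-(1-bromoethenyl)-3-methyl-2-oxocyclohex-3-en-1-yl trifluoromethanesulfonate | C=C(Br)[C@H]1CC=C(C)C(=O)[C@@H]1OS(=O)(=O)C(F)(F)F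
F6 | step 10 | (1S,2S,3S,4R,6S)-6-chloro-4-[(3RS)-3-hydroxy-6-methylhepta-1,5-dien-2-yl]-3-(4-methoxyphenoxy)-1-methylcyclohexane-1,2-diol | C=C(C(O)CC=C(C)C)[C@H]1C[C@H](Cl)[C@@](C)(O)[C@@H](O)[C@H]1Oc1ccc(OC)cc1
F7 | step 10 | (1S,2S,3S,4R,6S)-6-chloro-3-(4-methoxyphenoxy)-1-methyl-4-(6-methyl-3-oxohepta-1,5-dien-2-yl)cyclohexane-1,2-diol | C=C(C(=O)CC=C(C)C)[C@H]1C[C@H](Cl)[C@@](C)(O)[C@@H](O)[C@H]1Oc1ccc(OC)cc1
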